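## Structural features

The target is a diester built on a 1-arylpropan-1-ol: its single benzene ring carries the stereogenic side chain at C1, a free hydroxyl at C3, methoxy groups at C4 and C5, and hydrogen only at C2 and C6. The benzylic carbon is the only stereocentre, (S), bonded to hydrogen, ethyl, ring carbon C1 and the ester oxygen; as it has no neighbouring stereocentre, its configuration must come from a reagent or catalyst. The acyl part is a (Z)-2-(acyloxymethyl)but-2-enoate whose CH2–O carries an angelate, so there are two trisubstituted enoates, each with the β-methyl cis to its carbonyl group, the less stable geometry. Both alkenes can isomerise under nucleophilic catalysis (amines, phosphines), radicals, heat or strong acid, and the inner unit is an activated allylic ester, open to SN2' displacement and to ionisation by low-valent metals. The benzylic ester lies para to the C4 methoxy group, which makes it sensitive to acid and to hydrogenolysis, and the phenol must be masked whenever an organolithium or an acyl donor is present. The real difficulties are three: telling one of three ring oxygens apart, setting an isolated benzylic stereocentre, and carrying a geometrically fragile diester through the endgame. The key step uses the substitution pattern of the benzylic carbon, which is attached to ring carbon C1, to an ethyl group and to oxygen, so the C1–benzylic bond can be formed by shifting the aryl group from boron onto an α-oxygenated carbon of defined configuration; the ring pattern helps, because in the silylated phenol the carbon that becomes C1 bears the only C–H without an ortho neighbour, so boron can be placed there directly.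

## Logic of the disconnections

**21 to 20.** The phenolic O–H is traced back to an O–Si bond. The phenol has to be masked through the organolithium and acylation steps, and a silyl ether can be removed by buffered fluoride, which needs neither acid (benzylic ester) nor free base (Z-enoates, allylic ester). The skeleton is not simplified, but every earlier step becomes chemoselective. The forward step must not release a free phenoxide or basic fluoride.

**20 to 11 and 18.** The acyl C–O bond of the benzylic ester is cut. This divides the molecule into two halves of similar size: 11 holds the arene and the stereocentre, 18 holds both Z-alkenes. Because the C–O bond of the carbinol is not touched, the configuration of 11 is carried over unchanged. The forward step needs acyl activation of 18 without a nucleophilic catalyst, so that neither alkene geometry nor the allylic ester is lost.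

**11 to 10.** The benzylic C–O bond is exchanged for a C–B bond. A C–B bond can be made with control of configuration during C–C bond formation and is oxidised with retention. The problem of an enantioselective C–O bond thus becomes one of an enantioselective C–C bond. The oxidant must be mild enough for the aryl silyl ether.

**10 to 4 and 7 (through 9 and 8).** The bond between aryl C1 and the benzylic carbon is cut. This is the largest simplification: the only bond between ring and chain and the only stereocentre are formed together from an achiral arylboronate and an achiral three-carbon carbamate. The forward step needs enantiotopos-selective deprotonation of 7 to 8 by a chiral diamine, borylation with retention to 9, and aryl migration with inversion. The (R) configuration of 8 is required for (S)-10.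

**4 to 2 and 3, then 2 to 1.** The aryl C–B bond is traced to a C–H bond, and the O–Si bond to the free phenol. In 2 that C–H is the only one without an ortho substituent, so a sterically governed C–H borylation can find it. This reaches 1, in which the three ring oxygens are already differentiated. The silyl group has two tasks in the forward direction: protection, and blocking the neighbouring C–H.

**7 to 5 and 6.** The acyl C–O bond of the carbamate is cut, leading to 5 and 6. The carbamate serves as directing group for lithiation, as the anchor that keeps the carbanion configured, and as the leaving group in the migration. The forward step is a plain O-acylation.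

**18 to 17, then 17 to 14 and 15.** The acid is traced to its tert-butyl ester, the one ester in the molecule that is cleaved by alkyl–oxygen fission under acid, without nucleophile or base. Then the acyl C–O bond of the angelate is cut. This gives two small Z-configured pieces. The forward acylation must activate 15 without Z to E isomerisation.

**14 to 12.** The bond between the α-carbon and the hydroxymethyl carbon is cut together with the β C–H bond, leading to 12 and a one-carbon aldehyde reagent. Syn addition of hydrogen and metal across the triple bond places H and the future CH2OH on the same side, which is exactly methyl cis to the ester. Two bonds and the alkene geometry are gained in one operation. The forward step needs conjugate hydrometalation in preference to carbonyl reduction, and C–C bond formation before the geometry can drift.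

## Other disconnections considered

Alternative 1: The benzene ring itself is dismantled. The ring bonds C2–C3 and C1–C6 are cut, leading to 3,4-dimethoxyfuran A1 and pent-1-yn-3-one A2.
- **Forward key step.** A [4+2] cycloaddition of A1 and A2 would give the 7-oxanorbornadiene A3. BF3·OEt2 in the same flask would open the oxygen bridge and aromatise A3 to 1-(3-hydroxy-4,5-dimethoxyphenyl)propan-1-one A4. Silylation of A4 and an enantioselective ketone reduction would then join the chosen route at 11.
- **In its favour.** The free hydroxyl of A4 comes from the bridge oxygen and is differentiated from the methyl ethers by construction. The side chain arrives as a ketone, so the stereocentre can be set by a catalytic reduction without a stoichiometric chiral diamine or −78 °C. On this point the alternative is better than the chosen plan.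
- **Against it here.** A1 is a specialty diene, electron-rich and acid-sensitive, that may have to be made over several steps. A2 is volatile and prone to polymerise. Furan cycloadditions are reversible. The oxygen bridge of A3 must break at the bridgehead next to the acyl-bearing carbon and stay on the other bridgehead. The acyl group should favour this sense, since the other ionisation would place positive charge on the acyl-bearing carbon, but opening the other way would put the hydroxyl ortho to the acyl group.
- **Comparison.** Structurally, the alternative builds a ring that the chosen plan simply buys. Mechanistically, it separates ring construction from stereocontrol, whereas the chosen key step forms the C–C bond and the stereocentre together. In step count it is equal or slightly shorter up to 11 if A1 is purchased (three operations against five), and longer if A1 must be prepared.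

Alternative 2: The phenolic C3–O bond is cut last, through C–B back to C–H.
- **Forward key step.** Reduction of 1-(3,4-dimethoxyphenyl)propan-1-one A5 would give the (S)-alcohol A6, and acylation of A6 with 18 would give the complete ester A7. Borylation of A7 with 3 under [Ir(cod)(OMe)]2 and 4,4'-di-tert-butyl-2,2'-bipyridine should occur at the C–H ortho to the methoxy group and meta to the side chain, giving the aryl boronate A8. Oxidation of the C–B bond of A8 would give 21.
- **In its favour.** No protecting group is needed, A5 is a commodity ketone, and the stereocentre again comes from a catalytic reduction. The arene line has four steps against six in the chosen plan. On step economy this alternative is the better one.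
- **Against it here.** The ring of A7 has no unhindered C–H. The site between two substituents is closed, and the choice between the other two rests on the size difference between a methoxy group and a branched benzylic substituent, so low reactivity and mixtures are plausible. The chosen plan borylates a ring with one uniquely free C–H, and on regiocontrol it is clearly better. A7 also exposes two electron-poor alkenes and an activated allylic ester to iridium boryl and hydride species. The later oxidation of the aryl–boron bond of A8 with basic peroxide invites Weitz–Scheffer epoxidation or ester cleavage.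
- **Comparison.** The alternative places its main selectivity risk on the most valuable intermediate at the last stage. The chosen plan takes its risks early, on simple compounds.

Alternative 3: The benzylic C–O bond (not the acyl C–O bond) is cut, and the stereocentre is formed in the same step.
- **Forward key step.** The carboxylate of 18 would attack the aryl-bearing terminus of the allyl complex formed from the cinnamyl methyl carbonate A9 and [Ir(cod)Cl]2 with a chiral phosphoramidite. The product would be the branched (S)-allylic ester A10. Saturation of the vinyl group of A10 would give 20.
- **In its favour.** One catalytic step joins the two halves and sets the configuration, so the chiral material is used in catalytic amount. On that count the alternative is better; in convergence it equals the chosen plan.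
- **Against it here.** A10 is a branched, benzylic and allylic ester of an electron-rich arene. It can ionise again, with loss of enantiomeric purity or drift to the linear isomer. Acid 18 itself contains an allylic ester that a low-valent metal can ionise. The vinyl group of A10 must then be reduced in the presence of two enoates and a C–O bond that is open to hydrogenolysis. A9 still needs the same protected, regiodefined arene plus several steps of chain building, so nothing is saved before the key step.
- **Comparison.** Step counts are similar. The chosen plan relies on stereospecific steps (retention, inversion, retention) and on an acylation that does not touch the stereocentre, so it is the more robust of the two.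

Key step: step 4

Assumption: (+)-sparteine, angelic acid and tert-butyl but-2-ynoate are taken as catalogue materials, and the descriptor stays (S) from 10 through 11 and 20 to 21 because the spatial arrangement is kept while boron (ranked below both carbon substituents) is replaced by oxygen (ranked above both).

## Route

Step 1
Reactants: 1 2,3-dimethoxyphenol
Product: 2 tert-butyl(2,3-dimethoxyphenoxy)dimethylsilane
Conditions: TBSCl, imidazole, DMF, rt
Reagents that add atoms: tert-butyldimethylsilyl chloride, CC(C)(C)[Si](C)(C)Cl
Why: Standard O-silylation of a phenol (substitution at silicon, imidazole as base and silyl-transfer agent). The silyl ether survives the later organolithium, boron and acylation steps and is the bulky group that blocks the adjacent C–H in step 2.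

Step 2
Reactants: 2 tert-butyl(2,3-dimethoxyphenoxy)dimethylsilane; 3 bis(pinacolato)diboron
Product: 4 2-[3-(tert-butyldimethylsilyloxy)-4,5-dimethoxyphenyl]-4,4,5,5-tetramethyl-1,3,2-dioxaborolane
Conditions: [Ir(cod)(OMe)]2 (1.5 mol%), 4,4'-di-tert-butyl-2,2'-bipyridine (3 mol%), THF, 80 °C
Reagents that add atoms: none
Why: Iridium-catalysed aromatic C–H borylation through a trivalent iridium tris(boryl) species is governed by sterics. Of the three ring C–H bonds of 2, only C5–H has no ortho substituent, so the boron should enter there alone.

Step 3
Reactants: 5 propan-1-ol; 6 N,N-diisopropylcarbamoyl chloride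
Product: 7 propyl N,N-diisopropylcarbamate
Conditions: Et3N, CH2Cl2, reflux
Reagents that add atoms: none
Why: O-Carbamoylation of a primary alcohol (nucleophilic acyl substitution) with Et3N taking up HCl. The hindered carbamate resists attack by s-BuLi at carbonyl and directs α-lithiation.

Step 4
Reactants: 7 propyl N,N-diisopropylcarbamate; 4 2-[3-(tert-butyldimethylsilyloxy)-4,5-dimethoxyphenyl]-4,4,5,5-tetramethyl-1,3,2-dioxaborolane
Product: 10 (S)-2-{1-[3-(tert-butyldimethylsilyloxy)-4,5-dimethoxyphenyl]propyl}-4,4,5,5-tetramethyl-1,3,2-dioxaborolane, via (R)-1-lithiopropyl N,N-diisopropylcarbamate 8 (not isolated), via lithium boronate complex 9 (not isolated)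
Conditions: 7 (1.4 equiv), s-BuLi (1.3 equiv), (+)-sparteine (1.3 equiv), Et2O, −78 °C, 5 h; 4 (1.0 equiv), −78 °C, 1 h; MgBr2·OEt2, −78 °C to reflux, 12 h
Reagents that add atoms: none
Why: The s-BuLi·(+)-sparteine complex, held by the carbamate carbonyl, removes the pro-R α-hydrogen of 7 and gives the (R)-organolithium 8, which keeps its configuration at −78 °C. Boronate 4 is captured with retention at carbon to give the tetracoordinate complex 9; capture is irreversible for a non-stabilised carbenoid, and it rests on the absence of ortho substituents in 4, since the donor groups lower the Lewis acidity of boron and help only in the next event. On warming, with MgBr2 assisting departure of the carbamate, the aryl group shifts from boron to carbon antiperiplanar to the C–O bond, so the carbon is inverted and (S)-10 results. The closest known reaction type is the lithiation–borylation of primary alkyl carbamates with aryl pinacol boronates, a Matteson-type 1,2-metalate rearrangement. No ring is closed. The new stereocentre is under reagent control by the diamine in the deprotonation and is then relayed stereospecifically, retention followed by inversion. The step needs aryl migration in preference to migration of a pinacol oxygen and no second homologation: the electron-rich aryl group is the better migrating group, and 4 is the limiting component while 10 forms only after the excess of 8 has decomposed on warming. The silyl ether and the methyl ethers meet no free s-BuLi, because 7 is used in slight excess over the base.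

Step 5
Reactants: 10 (S)-2-{1-[3-(tert-butyldimethylsilyloxy)-4,5-dimethoxyphenyl]propyl}-4,4,5,5-tetramethyl-1,3,2-dioxaborolane
Product: 11 (S)-1-[3-(tert-butyldimethylsilyloxy)-4,5-dimethoxyphenyl]propan-1-ol
Conditions: NaBO3·4H2O, THF/H2O (1:1), rt
Reagents that add atoms: sodium perborate tetrahydrate (as the dimeric peroxoborate), [Na+].[Na+].O[B-]1(O)OO[B-](O)(O)OO1
Why: Oxidation of a C–B bond by a peroxoborate proceeds by 1,2-shift of carbon from boron to oxygen with retention, so (S)-10 should give (S)-11. Perborate is chosen over NaOH/H2O2 because its mild basicity should leave the aryl silyl ether in place.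

Step 6
Reactants: 12 tert-butyl but-2-ynoate
Product: 14 tert-butyl (Z)-2-(hydroxymethyl)but-2-enoate, via tert-butyl (E)-2-(diisobutylalumanyl)but-2-enoate 13 (not isolated)
Conditions: i-Bu2AlH, NMO, THF, 0 °C; then HCHO (gas, from paraformaldehyde), 0 °C to rt; aq. potassium sodium tartrate
Reagents that add atoms: formaldehyde, C=O
Why: The amine-oxide complex of i-Bu2AlH adds hydride to the β-carbon and aluminium to the α-carbon of the ynoate in syn fashion (vinylalumination), and the alkenylalane 13 is hydroxymethylated at the α-carbon with retention. If 13 reacts through its aluminium allenolate form, the aldehyde should still enter on the side of the β-hydrogen, so both pathways place the methyl group cis to the ester, the Z geometry.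

Step 7
Reactants: 14 tert-butyl (Z)-2-(hydroxymethyl)but-2-enoate; 15 angelic acid [(Z)-2-methylbut-2-enoic acid]
Product: 17 tert-butyl (Z)-2-({[(Z)-2-methylbut-2-enoyl]oxy}methyl)but-2-enoate, via angelic 2,4,6-trichlorobenzoic anhydride 16 (not isolated)
Conditions: 15, 2,4,6-Cl3C6H2COCl, Et3N, toluene, rt; then 14, 75 °C (no DMAP)
Reagents that add atoms: none
Why: Yamaguchi esterification: the primary alcohol attacks the less hindered angeloyl carbonyl of the mixed anhydride 16. Leaving out the nucleophilic pyridine catalyst removes the addition–elimination pathway by which angelates turn into tiglates.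

Step 8
Reactants: 17 tert-butyl (Z)-2-({[(Z)-2-methylbut-2-enoyl]oxy}methyl)but-2-enoate
Product: 18 (Z)-2-({[(Z)-2-methylbut-2-enoyl]oxy}methyl)but-2-enoic acid
Conditions: CF3CO2H/CH2Cl2 (1:4), 0 °C to rt
Reagents that add atoms: none
Why: Acidolysis of a tert-butyl ester by alkyl–oxygen fission with loss of 2-methylpropene. The two conjugated esters cannot ionise in this way, and no nucleophile or base is present to isomerise the Z-alkenes.

Step 9
Reactants: 11 (S)-1-[3-(tert-butyldimethylsilyloxy)-4,5-dimethoxyphenyl]propan-1-ol; 18 (Z)-2-({[(Z)-2-methylbut-2-enoyl]oxy}methyl)but-2-enoic acid
Product: 20 (S)-1-[3-(tert-butyldimethylsilyloxy)-4,5-dimethoxyphenyl]propyl (Z)-2-({[(Z)-2-methylbut-2-enoyl]oxy}methyl)but-2-enoate, via acyl 2,4,6-trichlorobenzoyl mixed anhydride 19 (not isolated)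
Conditions: 18 (1.5 equiv), 2,4,6-Cl3C6H2COCl, Et3N, toluene, rt; then 11, 70 °C (no DMAP)
Reagents that add atoms: none
Why: Yamaguchi esterification under the same catalyst-free conditions as step 7, with the secondary alcohol attacking the enoyl carbonyl of 19 and not the di-ortho-substituted aroyl carbonyl. Only the O–H bond of 11 reacts, so the (S) centre is retained, and without an amine nucleophile neither Z-alkene nor the allylic angelate should be disturbed.

Step 10
Reactants: 20 (S)-1-[3-(tert-butyldimethylsilyloxy)-4,5-dimethoxyphenyl]propyl (Z)-2-({[(Z)-2-methylbut-2-enoyl]oxy}methyl)but-2-enoate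
Product: 21 (S)-1-(3-hydroxy-4,5-dimethoxyphenyl)propyl (Z)-2-({[(Z)-2-methylbut-2-enoyl]oxy}methyl)but-2-enoate
Conditions: Bu4NF, AcOH (1:1), THF, 0 °C
Reagents that add atoms: none
Why: Fluoride cleaves the aryl O–Si bond readily because phenoxide is a good leaving group, and acetic acid protonates the phenoxide at once. No free base remains to attack the allylic ester or the enoates, and no strong acid reaches the para-methoxybenzylic ester.

## Compound list

1 | 2,3-dimethoxyphenol | COc1cccc(O)c1OC | starting material
2 | tert-butyl(2,3-dimethoxyphenoxy)dimethylsilane | COc1cccc(O[Si](C)(C)C(C)(C)C)c1OC | intermediate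
3 | bis(pinacolato)diboron | CC1(C)OB(OC1(C)C)B1OC(C)(C)C(C)(C)O1 | starting material
4 | 2-[3-(tert-butyldimethylsilyloxy)-4,5-dimethoxyphenyl]-4,4,5,5-tetramethyl-1,3,2-dioxaborolane | CC1(C)OB(OC1(C)C)c1cc(O[Si](C)(C)C(C)(C)C)c(OC)c(OC)c1 | intermediate
5 | propan-1-ol | CCCO | starting material
6 | N,N-diisopropylcarbamoyl chloride | CC(C)N(C(C)C)C(Cl)=O | starting material
7 | propyl N,N-diisopropylcarbamate | CCCOC(=O)N(C(C)C)C(C)C | intermediate
8 | (R)-1-lithiopropyl N,N-diisopropylcarbamate [(+)-sparteine complex] | CC[C@@H]([Li])OC(=O)N(C(C)C)C(C)C | intermediate
9 | lithium [3-(tert-butyldimethylsilyloxy)-4,5-dimethoxyphenyl][(R)-1-(N,N-diisopropylcarbamoyloxy)propyl](pinacolato)borate | [Li+].CC[C@H](OC(=O)N(C(C)C)C(C)C)[B-]1(OC(C)(C)C(C)(C)O1)c1cc(O[Si](C)(C)C(C)(C)C)c(OC)c(OC)c1 | intermediate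
10 | (S)-2-{1-[3-(tert-butyldimethylsilyloxy)-4,5-dimethoxyphenyl]propyl}-4,4,5,5-tetramethyl-1,3,2-dioxaborolane | CC1(C)OB(OC1(C)C)[C@@H](CC)c1cc(O[Si](C)(C)C(C)(C)C)c(OC)c(OC)c1 | intermediate
11 | (S)-1-[3-(tert-butyldimethylsilyloxy)-4,5-dimethoxyphenyl]propan-1-ol | O[C@@H](CC)c1cc(O[Si](C)(C)C(C)(C)C)c(OC)c(OC)c1 | intermediate
12 | tert-butyl but-2-ynoate | CC#CC(=O)OC(C)(C)C | starting material
13 | tert-butyl (E)-2-(diisobutylalumanyl)but-2-enoate (N-methylmorpholine N-oxide complex; methyl cis to the ester) | C/C=C(/[Al](CC(C)C)CC(C)C)C(=O)OC(C)(C)C | intermediate
14 | tert-butyl (Z)-2-(hydroxymethyl)but-2-enoate | C/C=C(/CO)C(=O)OC(C)(C)C | intermediate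
15 | angelic acid, (Z)-2-methylbut-2-enoic acid | C/C=C(/C)C(=O)O | starting material
16 | (Z)-2-methylbut-2-enoic 2,4,6-trichlorobenzoic anhydride | C/C=C(/C)C(=O)OC(=O)c1c(Cl)cc(Cl)cc1Cl | intermediate
17 | tert-butyl (Z)-2-({[(Z)-2-methylbut-2-enoyl]oxy}methyl)but-2-enoate | C/C=C(/C)C(=O)OC/C(=C/C)C(=O)OC(C)(C)C | intermediate
18 | (Z)-2-({[(Z)-2-methylbut-2-enoyl]oxy}methyl)but-2-enoic acid | C/C=C(/C)C(=O)OC/C(=C/C)C(=O)O | intermediate
19 | (Z)-2-({[(Z)-2-methylbut-2-enoyl]oxy}methyl)but-2-enoic 2,4,6-trichlorobenzoic anhydride | C/C=C(/C)C(=O)OC/C(=C/C)C(=O)OC(=O)c1c(Cl)cc(Cl)cc1Cl | intermediate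
20 | (S)-1-[3-(tert-butyldimethylsilyloxy)-4,5-dimethoxyphenyl]propyl (Z)-2-({[(Z)-2-methylbut-2-enoyl]oxy}methyl)but-2-enoate | C/C=C(/C)C(=O)OC/C(=C/C)C(=O)O[C@@H](CC)c1cc(O[Si](C)(C)C(C)(C)C)c(OC)c(OC)c1 | intermediate
21 | (S)-1-(3-hydroxy-4,5-dimethoxyphenyl)propyl (Z)-2-({[(Z)-2-methylbut-2-enoyl]oxy}methyl)but-2-enoate | C/C=C(/C)C(=O)OC/C(=C/C)C(=O)O[C@@H](CC)c1cc(O)c(OC)c(OC)c1 | target

## Step count and risks

Total step count: 10. Longest linear sequence: 6 (steps 1, 2, 4, 5, 9, 10); the acid branch (steps 6, 7, 8) and the carbamate (step 3) are convergent.

The steps least certain to work are the key step 4 and steps 6, 9, 7 and 10.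

**Key step, step 4.** The likeliest failures are incomplete or insufficiently selective deprotonation, which lowers the enantiomeric purity, and sluggish aryl migration from the pinacol boronate complex, which returns 4 after work-up. A second homologation is possible if migration starts while 8 is still present. The fallback sets out from 4 and comes back at 11, replacing the rearrangement by acylation and catalytic asymmetric reduction. A Suzuki–Miyaura-type acylation of 4 with propanoyl chloride (Pd(PPh3)4, K3PO4, toluene, 80 °C) should give 1-[3-(tert-butyldimethylsilyloxy)-4,5-dimethoxyphenyl]propan-1-one F1. Transfer hydrogenation with RuCl[(S,S)-TsDPEN](p-cymene) in HCO2H/Et3N should then give the (S)-alcohol 11, so step 5 is no longer needed.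

**Risk in step 6.** Carbonyl reduction of the ester may compete with conjugate hydroalumination. The alkene geometry may be lost if the alkenylalane equilibrates and is captured from the other side. Formaldehyde may polymerise before it is captured. The fallback sets out from 12 and comes back at 14. Syn-hydrostannation (Bu3SnH, Pd(PPh3)4 cat., THF, rt) should give tert-butyl (E)-2-(tributylstannyl)but-2-enoate F2. Iododestannylation (I2, CH2Cl2, 0 °C) should give tert-butyl (E)-2-iodobut-2-enoate F3 with retention. A Stille coupling with Bu3SnCH2OH (Pd(PPh3)4, dioxane, 90 °C) should then put the hydroxymethyl group where the iodine was and give 14 with the methyl group still cis to the ester.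

**Risk in step 9.** The activated acyl donor may undergo Z to E isomerisation or lose its allylic angelate by addition–elimination, and acylation of the hindered secondary benzylic alcohol without a nucleophilic catalyst may be slow. The fallback sets out from 11 and comes back at 20, building the acyl part on the alcohol so that no Z-enoate is ever activated at the carboxyl group. Esterification of 11 with but-2-ynoic acid (DCC, DMAP cat., CH2Cl2, 0 °C) should give (S)-1-[3-(tert-butyldimethylsilyloxy)-4,5-dimethoxyphenyl]propyl but-2-ynoate F4. Hydroalumination and hydroxymethylation as in step 6 should give (S)-1-[3-(tert-butyldimethylsilyloxy)-4,5-dimethoxyphenyl]propyl (Z)-2-(hydroxymethyl)but-2-enoate F5. Acylation of F5 with the mixed anhydride 16 as in step 7 should then give 20.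

**Risk in step 7.** The angeloyl unit may isomerise to the tigloyl unit while its carboxyl group is activated. The fallback sets out from 14 (with 15) and comes back at 17. A Mitsunobu esterification (PPh3, diisopropyl azodicarboxylate, THF, 0 °C) activates the primary alcohol instead of the acid; angelate then acts only as a carboxylate nucleophile and has no pathway to isomerise. No new compound is made on this path, so its entry is F0.

**Risk in step 10.** Desilylation may be incomplete under buffered conditions. With less buffering, the transient phenoxide or fluoride may displace the allylic angelate, add to an enoate or isomerise it. The fallback sets out from 11 and comes back at 21, exchanging the silyl ether for a group that is removed by light under neutral conditions. Desilylation of 11 (Bu4NF, THF) should give (S)-5-(1-hydroxypropyl)-2,3-dimethoxyphenol F6. Phenol-selective alkylation (2-nitrobenzyl bromide, K2CO3, acetone) should give (S)-1-[3,4-dimethoxy-5-(2-nitrobenzyloxy)phenyl]propan-1-ol F7. Esterification with 18 through 19 as in step 9 should give (S)-1-[3,4-dimethoxy-5-(2-nitrobenzyloxy)phenyl]propyl (Z)-2-({[(Z)-2-methylbut-2-enoyl]oxy}methyl)but-2-enoate F8. Irradiation at 365 nm in MeCN, a wavelength the enoates do not absorb, should release 21.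

## Further compounds

F1 | step 4 | 1-[3-(tert-butyldimethylsilyloxy)-4,5-dimethoxyphenyl]propan-1-one | CCC(=O)c1cc(O[Si](C)(C)C(C)(C)C)c(OC)c(OC)c1
F2 | step 6 | tert-butyl (E)-2-(tributylstannyl)but-2-enoate | C/C=C(/[Sn](CCCC)(CCCC)CCCC)C(=O)OC(C)(C)C
F3 | step 6 | tert-butyl (E)-2-iodobut-2-enoate | C/C=C(/I)C(=O)OC(C)(C)C
F0 | step 7 | none | none
F4 | step 9 | (S)-1-[3-(tert-butyldimethylsilyloxy)-4,5-dimethoxyphenyl]propyl but-2-ynoate | CC#CC(=O)O[C@@H](CC)c1cc(O[Si](C)(C)C(C)(C)C)c(OC)c(OC)c1
F5 | step 9 | (S)-1-[3-(tert-butyldimethylsilyloxy)-4,5-dimethoxyphenyl]propyl (Z)-2-(hydroxymethyl)but-2-enoate | C/C=C(/CO)C(=O)O[C@@H](CC)c1cc(O[Si](C)(C)C(C)(C)C)c(OC)c(OC)c1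
F6 | step 10 | (S)-5-(1-hydroxypropyl)-2,3-dimethoxyphenol | O[C@@H](CC)c1cc(O)c(OC)c(OC)c1
F7 | step 10 | (S)-1-[3,4-dimethoxy-5-(2-nitrobenzyloxy)phenyl]propan-1-ol | O[C@@H](CC)c1cc(OCc2ccccc2[N+](=O)[O-])c(OC)c(OC)c1
F8 | step 10 | (S)-1-[3,4-dimethoxy-5-(2-nitrobenzyloxy)phenyl]propyl (Z)-2-({[(Z)-2-methylbut-2-enoyl]oxy}methyl)but-2-enoate | C/C=C(/C)C(=O)OC/C(=C/C)C(=O)O[C@@H](CC)c1cc(OCc2ccccc2[N+](=O)[O-])c(OC)c(OC)c1
A1 | alternative 1 | 3,4-dimethoxyfuran | COc1cocc1OC
A2 | alternative 1 | pent-1-yn-3-one | CCC(=O)C#C
A3 | alternative 1 | 1-(5,6-dimethoxy-7-oxabicyclo[2.2.1]hepta-2,5-dien-2-yl)propan-1-one (racemic) | CCC(=O)C1=CC2OC1C(OC)=C2OC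
A4 | alternative 1 | 1-(3-hydroxy-4,5-dimethoxyphenyl)propan-1-one | CCC(=O)c1cc(O)c(OC)c(OC)c1
A5 | alternative 2 | 1-(3,4-dimethoxyphenyl)propan-1-one | CCC(=O)c1ccc(OC)c(OC)c1
A6 | alternative 2 | (S)-1-(3,4-dimethoxyphenyl)propan-1-ol | O[C@@H](CC)c1ccc(OC)c(OC)c1
A7 | alternative 2 | (S)-1-(3,4-dimethoxyphenyl)propyl (Z)-2-({[(Z)-2-methylbut-2-enoyl]oxy}methyl)but-2-enoate | C/C=C(/C)C(=O)OC/C(=C/C)C(=O)O[C@@H](CC)c1ccc(OC)c(OC)c1
A8 | alternative 2 | (S)-1-[3,4-dimethoxy-5-(4,4,5,5-tetramethyl-1,3,2-dioxaborolan-2-yl)phenyl]propyl (Z)-2-({[(Z)-2-methylbut-2-enoyl]oxy}methyl)but-2-enoate | C/C=C(/C)C(=O)OC/C(=C/C)C(=O)O[C@@H](CC)c1cc(B2OC(C)(C)C(C)(C)O2)c(OC)c(OC)c1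
A9 | alternative 3 | (E)-3-[3-(tert-butyldimethylsilyloxy)-4,5-dimethoxyphenyl]allyl methyl carbonate | COC(=O)OC/C=C/c1cc(O[Si](C)(C)C(C)(C)C)c(OC)c(OC)c1
A10 | alternative 3 | (S)-1-[3-(tert-butyldimethylsilyloxy)-4,5-dimethoxyphenyl]allyl (Z)-2-({[(Z)-2-methylbut-2-enoyl]oxy}methyl)but-2-enoate | C/C=C(/C)C(=O)OC/C(=C/C)C(=O)O[C@@H](C=C)c1cc(O[Si](C)(C)C(C)(C)C)c(OC)c(OC)c1
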